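The constants used here were drawn at random within sensible limits; what happens was integrated by code.

The clock stops at 40 s, so I ask what free monomer can do in that time. I follow two ways out: into chains through a living end, or into uncatalysed product by itself.

free monomer 0.10 M; transfer agent 1.00 mM; initiator 6.2 mM; time 40 s

    free monomer + initiator → living end + monomer in chains (k1 = 3.61 M⁻¹ s⁻¹)
    free monomer + living end → monomer in chains + living end, rate k2*[living end]*[free monomer] (k2 = 6.32 M⁻¹ s⁻¹)
    living end + transfer agent → dead chain (k3 = 16.2 M⁻¹ s⁻¹)
    free monomer → uncatalysed product (k4 = 0.00524 s⁻¹)
    living end + monomer in chains → dead end (k5 = 0.162 M⁻¹ s⁻¹)

* whether the average number of monomer units in a chain (chains begun, living or dead) reaches 3.0 by 40 s (no / yes)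
* average number of monomer units in a chain (chains begun, living or dead) at 40 s

- the average divides the monomer in chains by the number of chains begun, living and dead together
- run time (flask): 40 s

Both ways are first order in [free monomer], pseudo-first-order while [living end] holds steady, so when I divide one rate by the other, [free monomer] and time drop out. I need [living end] first. In this flask the initiator has a half-life of 1.92 s at the charged [free monomer], far shorter than the run, so I count 6.2 mM of chains begun. The transfer agent lasts 11.9 s against those ends, also shorter than the run, so I let it take 1.00 mM of them and reckon with [living end] at 5.20 mM as an estimate. I set step 5 aside: its time on a living end is 61.7 s even with the whole charge in chains, longer than the run but not by much, so my count of ends runs high.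

That leaves two times: free monomer lasts 30.4 s against the living ends and 191 s by itself. Their ratio is 6.27. This split is the monomer going into chains for each one going to uncatalysed product, a selectivity factor. So 86.2 % of what reacts enters chains. Together the two ways leave 21.8 % of the free monomer at the stop, which puts 0.0675 M in chains, or 10.9 units per chain, above 3.0, so I answer yes.

The forecast gives yes and 10.3, lower than mine, in the words “About three-quarters of the monomer is therefore used”.

The flask gives yes and 10.3, lower than my figure, and its average passes 3.0 at 5.59 s. At 13.9 s the rate of step 2 over step 4 reads 6.3, about my split, but by 40.0 s [living end] is 0.00402 M, below my count, and the split reckoned from it is 4.85. At that time the flask holds monomer in chains at 64.1 % of the charge and uncatalysed product at 10.9 %.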